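Numbering: bicyclo[9.3.1]pentadecane; C1/C11 bridgeheads, C3=C4 and C7=C8 alkenes, C12 spiro-epoxide carbon, C15 the carboxyl-bearing bridge. Ring A (C1, C11–C15) is closed at C1–C14 by a 6-endo intramolecular Michael addition: the enolate of a temporary cyclic anhydride tying the C15 carboxyl to C2 attacks a C12–C14 vinyl ketone. The step exploits the cis relation of the C15 carboxyl and C2 on ring A: the anhydride ring forces cis fusion, relaying the C15 quaternary centre to C1. The precursor is an acyclic 2,2-disubstituted succinic acid carrying the (Z,Z)-iodo-diene chain, from an enantioselective Ireland–Claisen rearrangement; Negishi macrocyclisation (C2–C3) and methylene transfer finish.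

Key step: step 15

Assumption: the (4S,5S)-configured boron controller of step 10 is taken to deliver the (2R,3S) acid 20; if it delivers the antipode, its (4R,5R) enantiomer is used and nothing else changes.

Step 1
Reactants: 1 but-3-yn-1-ol; 2 2-(3-chloropropyl)-1,3-dioxolane
Product: 3 7-(1,3-dioxolan-2-yl)hept-3-yn-1-ol
Conditions: n-BuLi (2.1 equiv), THF/DMPU, −78 → −20 °C; 2, NaI (cat.), → rt
Reagents that add atoms: none
Why: Acetylide SN2 alkylation; in the C,O-dilithio derivative of 1 the alkynyl carbon is the more nucleophilic site and displaces the primary halide, while the acetal is inert to base.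

Step 2
Reactants: 3 7-(1,3-dioxolan-2-yl)hept-3-yn-1-ol
Product: 4 (3Z)-7-(1,3-dioxolan-2-yl)-4-methylhept-3-en-1-ol
Conditions: MeMgBr (4 equiv), Fe(acac)3 (10 mol %), THF, −20 → 0 °C; aq. NH4Cl
Reagents that add atoms: methylmagnesium bromide, C[Mg]Br
Why: Alkoxide-directed iron-catalysed carbomagnesiation of the homopropargylic alcohol adds CH3 (to the distal alkyne carbon) and Mg syn, so protonolysis should give the Z-trisubstituted alkene that becomes C7=C8 (C6 cis to C9).

Step 3
Reactants: 4 (3Z)-7-(1,3-dioxolan-2-yl)-4-methylhept-3-en-1-ol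
Product: 5 2-[(4Z)-7-bromo-4-methylhept-4-en-1-yl]-1,3-dioxolane
Conditions: CBr4, PPh3, 2,6-lutidine, CH2Cl2, 0 °C
Reagents that add atoms: tetrabromomethane, BrC(Br)(Br)Br
Why: Appel reaction of the primary alcohol (SN2 on the alkoxyphosphonium ion), buffered so that the acetal survives.

Step 4
Reactants: 5 2-[(4Z)-7-bromo-4-methylhept-4-en-1-yl]-1,3-dioxolane
Product: 9 2-[(4Z,8Z)-9-iodo-4,8-dimethylnona-4,8-dien-1-yl]-1,3-dioxolane, via alkylmagnesium bromide 6 (not isolated), via alkylcopper 7 (not isolated), via alkenylcopper 8 (not isolated)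
Conditions: Mg, Et2O; CuBr·SMe2, Et2O/Me2S, −45 °C; propyne, −25 °C; I2, −50 → 0 °C
Reagents that add atoms: propyne, CC#C; iodine, II
Why: Syn-carbocupration of propyne puts the alkyl group on the internal carbon cis to copper and iodinolysis proceeds with retention, which fixes the (Z)-iodoalkene that becomes C3=C4 (C5 cis to iodine).

Step 5
Reactants: 9 2-[(4Z,8Z)-9-iodo-4,8-dimethylnona-4,8-dien-1-yl]-1,3-dioxolane
Product: 11 (5Z,9Z)-10-iodo-5,9-dimethyldeca-5,9-dienoic acid, via aldehyde 10 (not isolated)
Conditions: 1 M H2SO4, acetone, rt; then CrO3, H2SO4, acetone, 0 °C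
Reagents that add atoms: water, O
Why: Acetal hydrolysis followed by Jones oxidation of the aldehyde hydrate; the trisubstituted alkene and the iodoalkene are inert to both.

Step 6
Reactants: 12 methyl 2-[bis(2,2,2-trifluoroethoxy)phosphoryl]acetate; 13 5-bromo-2-methylpent-2-ene
Product: 14 methyl 2-[bis(2,2,2-trifluoroethoxy)phosphoryl]-6-methylhept-5-enoate (racemic)
Conditions: KOt-Bu, NaI (cat.), THF/DMSO, 0 → 50 °C
Reagents that add atoms: none
Why: SN2 C-alkylation of the doubly stabilised phosphonoacetate anion by the primary bromide.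

Step 7
Reactants: 14 methyl 2-[bis(2,2,2-trifluoroethoxy)phosphoryl]-6-methylhept-5-enoate; 15 (tert-butyldimethylsilyloxy)acetaldehyde
Product: 16 methyl (2Z)-2-[2-(tert-butyldimethylsilyloxy)ethylidene]-6-methylhept-5-enoate
Conditions: KN(SiMe3)2, 18-crown-6, THF, −78 °C
Reagents that add atoms: none
Why: Still–Gennari olefination; the electron-poor phosphonate eliminates from the kinetically formed adduct and should give the Z-enoate (CO2Me cis to CH2OSi).

Step 8
Reactants: 16 methyl (2Z)-2-[2-(tert-butyldimethylsilyloxy)ethylidene]-6-methylhept-5-enoate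
Product: 17 methyl (2Z)-2-(2-bromoethylidene)-6-methylhept-5-enoate
Conditions: Ph3PBr2, CH2Cl2, 0 °C
Reagents that add atoms: dibromotriphenylphosphorane, BrP(Br)(c1ccccc1)(c1ccccc1)c1ccccc1
Why: Direct conversion of the primary silyl ether into the bromide, so that the free (Z)-γ-hydroxy enoate, which would lactonise, is never formed.

Step 9
Reactants: 11 (5Z,9Z)-10-iodo-5,9-dimethyldeca-5,9-dienoic acid; 17 methyl (2Z)-2-(2-bromoethylidene)-6-methylhept-5-enoate
Product: 18 (2Z)-3-(methoxycarbonyl)-7-methylocta-2,6-dien-1-yl (5Z,9Z)-10-iodo-5,9-dimethyldeca-5,9-dienoate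
Conditions: Cs2CO3, DMF, 0 °C → rt
Reagents that add atoms: none
Why: SN2 O-alkylation of the caesium carboxylate by the primary allylic bromide; SN2′ attack at the fully substituted ester-bearing carbon is disfavoured.

Step 10
Reactants: 18 (2Z)-3-(methoxycarbonyl)-7-methylocta-2,6-dien-1-yl (5Z,9Z)-10-iodo-5,9-dimethyldeca-5,9-dienoate
Product: 20 (2R,3S)-3-ethenyl-2-[(3Z,7Z)-8-iodo-3,7-dimethylocta-3,7-dien-1-yl]-3-(methoxycarbonyl)-7-methyloct-6-enoic acid, via boron ketene acetal 19 (not isolated)
Conditions: (4S,5S)-2-bromo-4,5-diphenyl-1,3-bis{[3,5-bis(trifluoromethyl)phenyl]sulfonyl}-1,3,2-diazaborolidine (1.5 equiv), Et3N, toluene/hexane, −78 °C, then 4 °C, 7 d; aq. work-up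
Reagents that add atoms: none
Why: Enantioselective Ireland–Claisen rearrangement; soft enolisation gives the E(O) boron ketene acetal 19, which rearranges through a chair with the C10 chain and the (Z)-CO2Me group both axial, setting C11 and the quaternary C15 (C10 arm anti to CO2Me) under control of the chiral boron ligand.

Step 11
Reactants: 20 (2R,3S)-3-ethenyl-2-[(3Z,7Z)-8-iodo-3,7-dimethylocta-3,7-dien-1-yl]-3-(methoxycarbonyl)-7-methyloct-6-enoic acid
Product: 22 N-methoxy-N-methylamide of 20, via acid chloride 21 (not isolated)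
Conditions: (COCl)2, DMF (cat.), CH2Cl2, 0 °C; MeNH(OMe)·HCl, pyridine, 0 °C → rt
Reagents that add atoms: N,O-dimethylhydroxylamine hydrochloride, CNOC.Cl
Why: Acylation of the hydroxylamine through the acid chloride gives the Weinreb amide of the hindered acid without touching the neopentyl methyl ester.

Step 12
Reactants: 22 N-methoxy-N-methylamide of 20
Product: 25 γ-lactone between the C15 carboxyl and C2 (Weinreb amide retained), via alkylborane 23 (not isolated), via hydroxy ester 24 (not isolated)
Conditions: 9-BBN (1.3 equiv), THF, rt; NaOH, H2O2, 0 °C; PPTS (cat.), CH2Cl2, rt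
Reagents that add atoms: hydrogen peroxide, OO
Why: 9-BBN hydroborates only the monosubstituted vinyl group (anti-Markovnikov) and the primary alcohol 24 then closes onto the neighbouring methyl ester (5-exo-trig lactonisation, Thorpe–Ingold assisted).

Step 13
Reactants: 25 γ-lactone between the C15 carboxyl and C2
Product: 27 2,2-disubstituted succinic acid (C15–CO2H and C1H2–C2O2H), via lithium hydroxy carboxylate 26 (not isolated)
Conditions: LiOH, THF/H2O, rt; then NaHCO3, TEMPO (cat.), PhI(OAc)2, MeCN/H2O, 0 °C → rt; 1 M HCl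
Reagents that add atoms: lithium hydroxide, [Li+].[OH-]; water, O
Why: Saponification opens the lactone and the buffered nitroxyl-catalysed oxidation takes the primary alcohol of the carboxylate to the acid before relactonisation, leaving alkenes, iodoalkene and Weinreb amide untouched.

Step 14
Reactants: 27 2,2-disubstituted succinic acid
Product: 28 vinyl ketone diacid (C12 ketone, C13=C14 vinyl)
Conditions: CH2=CHMgBr (6 equiv), THF, −20 °C → rt; aq. citric acid
Reagents that add atoms: vinylmagnesium bromide, C=C[Mg]Br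
Why: Weinreb ketone synthesis; the chelated tetrahedral adduct survives until work-up, so the enone never meets the Grignard reagent, and the two carboxylates are inert.

Step 15
Reactants: 28 vinyl ketone diacid
Product: 31 cis-fused bicyclic anhydride with ring A closed and a C12–C13 silyl enol ether, via cyclic anhydride 29 (not isolated), via lithium enolate 30 (not isolated)
Conditions: Ac2O, CH2Cl2, 40 °C, evaporate; LiN(SiMe3)2 (1.05 equiv), THF, −78 °C; t-BuMe2SiOTf (1.2 equiv), −78 °C; pH 7 buffer
Reagents that add atoms: tert-butyldimethylsilyl trifluoromethanesulfonate, CC(C)(C)[Si](C)(C)OS(=O)(=O)C(F)(F)F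
Why: Proposed new method: LiN(SiMe3)2 removes a hydrogen from the only unhindered acidic position of anhydride 29, its ring CH2 (the future C1), and the anhydride enolate adds to the terminal carbon (C14) of the vinyl ketone, making the C1–C14 bond and closing ring A; the C12–C13 enolate 30 so formed is trapped on oxygen by the silyl triflate. The closest known reactions are the Michael addition of homophthalic anhydride enolates to enones (Tamura reaction) and the intramolecular Michael addition of lactone enolates to vinyl ketones; a simple succinic anhydride enolate is not known to have been used in this way. Ring A closes in a 6-(enolexo)-endo-trig mode while the five-membered anhydride ring is kept. The new stereocentre C1 is controlled by that ring: the tether starts from C15 on one face of the planar enolate and can deliver C14 to C1 only on this face, so the two rings become cis-fused and C2 ends up cis to the C15 carbonyl carbon, as the target requires. The step needs deprotonation of the anhydride CH2 rather than the tertiary α′-hydrogen at C11, and 1,4- rather than 1,2-addition; the first is secured by the higher acidity and accessibility of the anhydride position with one equivalent of hindered base at −78 °C, the second by the strain of the four-membered alternative. O-Silylation at −78 °C keeps enolate 30 from acylating itself and masks the ketone for step 16.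

Step 16
Reactants: 31 cis-fused bicyclic anhydride silyl enol ether
Product: 33 cis-fused keto γ-lactone (C15 carbonyl–O–C2H2; C12 ketone), via lithium hydroxy carboxylate 32 (not isolated)
Conditions: LiBH(s-Bu)3 (2.5 equiv), THF, −78 → 0 °C; then 1 M HCl, THF, rt
Reagents that add atoms: none
Why: The bulky hydride should attack the less hindered anhydride carbonyl (C2, next to the tertiary C1) rather than the one on the quaternary C15, and acid work-up hydrolyses the enol ether (protonation at C13, C11 untouched) and closes the hydroxy acid to the γ-lactone.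

Step 17
Reactants: 33 cis-fused keto γ-lactone
Product: 37 (1R,11R,15S,3Z,7Z)-4,8-dimethyl-15-(4-methylpent-3-en-1-yl)-12-oxobicyclo[9.3.1]pentadeca-3,7-diene-15-carboxylic acid, via iodo silyl ester 34 (not isolated), via alkylzinc iodide 35 (not isolated), via macrocyclic silyl ester 36 (not isolated)
Conditions: Me3SiSiMe3, I2, CHCl3, 50 °C, dark, evaporate; Zn, LiCl, THF, 35 °C; slow addition to Pd(OAc)2 (10 mol %), SPhos (20 mol %), THF/NMP, 50 °C, 1 mM; aq. NH4Cl
Reagents that add atoms: none
Why: Iodide opens the lactone by SN2 at the primary O–CH2 carbon (C2), zinc inserts only into the C(sp3)–I bond of silyl ester 34, and intramolecular Negishi coupling with the (Z)-iodoalkene forms C2–C3 with retention of alkene geometry, closing the 12-membered ring B without ever exposing the iodide to a free carboxylate.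

Step 18
Reactants: 37 bicyclic keto acid
Product: 38 (1R,11R,12S,15S,3Z,7Z)-4,8-dimethyl-15-(4-methylpent-3-en-1-yl)spiro[bicyclo[9.3.1]pentadeca-3,7-diene-12,2'-oxirane]-15-carboxylic acid (CNP0116395.1)
Conditions: Me3S+ I− (3 equiv), KN(SiMe3)2 (4 equiv), THF/DMSO, −10 → 0 °C; pH 5 buffer
Reagents that add atoms: trimethylsulfonium iodide, C[S+](C)C.[I-]
Why: Corey–Chaykovsky epoxidation of the carboxylate; the irreversible addition of dimethylsulfonium methylide should occur on the ketone face anti to the C10 arm on the adjacent C11 and anti to the 4-methylpent-3-enyl group, placing the new CH2 cis to H-11 and the oxygen trans to the carboxylate (12S).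

Compound list
1 | but-3-yn-1-ol | C#CCCO | starting material
2 | 2-(3-chloropropyl)-1,3-dioxolane | ClCCCC1OCCO1 | starting material
3 | 7-(1,3-dioxolan-2-yl)hept-3-yn-1-ol | OCCC#CCCCC1OCCO1 | intermediate
4 | (3Z)-7-(1,3-dioxolan-2-yl)-4-methylhept-3-en-1-ol | OCC/C=C(/C)CCCC1OCCO1 | intermediate
5 | 2-[(4Z)-7-bromo-4-methylhept-4-en-1-yl]-1,3-dioxolane | BrCC/C=C(/C)CCCC1OCCO1 | intermediate
6 | alkylmagnesium bromide from 5 | Br[Mg]CC/C=C(/C)CCCC1OCCO1 | intermediate (not isolated)
7 | alkylcopper from 6 | [Cu]CC/C=C(/C)CCCC1OCCO1 | intermediate (not isolated)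
8 | (Z)-alkenylcopper from 7 and propyne | [Cu]/C=C(/C)CC/C=C(/C)CCCC1OCCO1 | intermediate (not isolated)
9 | 2-[(4Z,8Z)-9-iodo-4,8-dimethylnona-4,8-dien-1-yl]-1,3-dioxolane | I/C=C(/C)CC/C=C(/C)CCCC1OCCO1 | intermediate
10 | (5Z,9Z)-10-iodo-5,9-dimethyldeca-5,9-dienal | I/C=C(/C)CC/C=C(/C)CCCC=O | intermediate (not isolated)
11 | (5Z,9Z)-10-iodo-5,9-dimethyldeca-5,9-dienoic acid | I/C=C(/C)CC/C=C(/C)CCCC(=O)O | intermediate
12 | methyl 2-[bis(2,2,2-trifluoroethoxy)phosphoryl]acetate | COC(=O)CP(=O)(OCC(F)(F)F)OCC(F)(F)F | starting material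
13 | 5-bromo-2-methylpent-2-ene | CC(C)=CCCBr | starting material
14 | methyl 2-[bis(2,2,2-trifluoroethoxy)phosphoryl]-6-methylhept-5-enoate (racemic) | COC(=O)C(CCC=C(C)C)P(=O)(OCC(F)(F)F)OCC(F)(F)F | intermediate
15 | (tert-butyldimethylsilyloxy)acetaldehyde | O=CCO[Si](C)(C)C(C)(C)C | starting material
16 | methyl (2Z)-2-[2-(tert-butyldimethylsilyloxy)ethylidene]-6-methylhept-5-enoate | COC(=O)/C(=C\CO[Si](C)(C)C(C)(C)C)CCC=C(C)C | intermediate
17 | methyl (2Z)-2-(2-bromoethylidene)-6-methylhept-5-enoate | COC(=O)/C(=C\CBr)CCC=C(C)C | intermediate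
18 | (2Z)-3-(methoxycarbonyl)-7-methylocta-2,6-dien-1-yl (5Z,9Z)-10-iodo-5,9-dimethyldeca-5,9-dienoate | I/C=C(/C)CC/C=C(/C)CCCC(=O)OC/C=C(\C(=O)OC)CCC=C(C)C | intermediate
19 | E(O) boron ketene acetal of 18, boron held in the (4S,5S)-diazaborolidine | I/C=C(/C)CC/C=C(/C)CC/C=C(\OC/C=C(\C(=O)OC)CCC=C(C)C)OB1N(S(=O)(=O)c2cc(C(F)(F)F)cc(C(F)(F)F)c2)[C@@H](c2ccccc2)[C@H](c2ccccc2)N1S(=O)(=O)c2cc(C(F)(F)F)cc(C(F)(F)F)c2 | intermediate (not isolated)
20 | (2R,3S)-3-ethenyl-2-[(3Z,7Z)-8-iodo-3,7-dimethylocta-3,7-dien-1-yl]-3-(methoxycarbonyl)-7-methyloct-6-enoic acid (C2 = future C11, C3 = future C15) | CC(C)=CCC[C@]([C@@H](CC/C(C)=C\CC/C(C)=C\I)C(=O)O)(C(=O)OC)C=C | intermediate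
21 | acid chloride of 20 | CC(C)=CCC[C@]([C@@H](CC/C(C)=C\CC/C(C)=C\I)C(Cl)=O)(C(=O)OC)C=C | intermediate (not isolated)
22 | N-methoxy-N-methylamide of 20 (both stereocentres unchanged) | CC(C)=CCC[C@]([C@@H](CC/C(C)=C\CC/C(C)=C\I)C(=O)N(C)OC)(C(=O)OC)C=C | intermediate
23 | B-alkyl-9-borabicyclo[3.3.1]nonane from the vinyl group of 22 | CC(C)=CCC[C@]([C@@H](CC/C(C)=C\CC/C(C)=C\I)C(=O)N(C)OC)(C(=O)OC)CCB1C2CCCC1CCC2 | intermediate (not isolated)
24 | γ-hydroxy methyl ester (CH2CH2OH in place of the vinyl group of 22) | CC(C)=CCC[C@]([C@@H](CC/C(C)=C\CC/C(C)=C\I)C(=O)N(C)OC)(C(=O)OC)CCO | intermediate (not isolated)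
25 | γ-lactone: dihydrofuran-2(3H)-one whose C3 (future C15) carries the 4-methylpent-3-enyl group and the amide-bearing carbon (future C11) | CC(C)=CCC[C@]1([C@@H](CC/C(C)=C\CC/C(C)=C\I)C(=O)N(C)OC)C(=O)OCC1 | intermediate
26 | lithium carboxylate of the ring-opened hydroxy acid of 25 | CC(C)=CCC[C@]([C@@H](CC/C(C)=C\CC/C(C)=C\I)C(=O)N(C)OC)(C(=O)[O-])CCO.[Li+] | intermediate (not isolated)
27 | 2,2-disubstituted succinic acid (C15 bears CO2H, CH2CO2H, the 4-methylpent-3-enyl group and C11; C11 bears the Weinreb amide and the C10 chain) | CC(C)=CCC[C@]([C@@H](CC/C(C)=C\CC/C(C)=C\I)C(=O)N(C)OC)(C(=O)O)CC(=O)O | intermediate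
28 | vinyl ketone diacid (27 with the amide replaced by C(=O)CH=CH2) | CC(C)=CCC[C@]([C@@H](CC/C(C)=C\CC/C(C)=C\I)C(=O)C=C)(C(=O)O)CC(=O)O | intermediate
29 | cyclic succinic anhydride of 28 | CC(C)=CCC[C@]1([C@@H](CC/C(C)=C\CC/C(C)=C\I)C(=O)C=C)C(=O)OC(=O)C1 | intermediate (not isolated)
30 | lithium C12–C13 enolate of the ring-A-closed cis-fused anhydride | CC(C)=CCC[C@]12C(=O)OC(=O)[C@H]1CC=C([O-])[C@@H]2CC/C(C)=C\CC/C(C)=C\I.[Li+] | intermediate (not isolated)
31 | cis-fused bicyclic anhydride, ring A closed, C12–C13 tert-butyldimethylsilyl enol ether; C10 arm on C11 trans to the C15 carbonyl carbon | CC(C)=CCC[C@]12C(=O)OC(=O)[C@H]1CC=C(O[Si](C)(C)C(C)(C)C)[C@@H]2CC/C(C)=C\CC/C(C)=C\I | intermediate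
32 | lithium C15-carboxylate with C2 hydroxymethyl on C1, enol ether intact | CC(C)=CCC[C@]1(C(=O)[O-])[C@@H](CO)CC=C(O[Si](C)(C)C(C)(C)C)[C@@H]1CC/C(C)=C\CC/C(C)=C\I.[Li+] | intermediate (not isolated)
33 | cis-fused keto γ-lactone (C15 carbonyl–O–C2H2 on C1; C12 ketone) | CC(C)=CCC[C@]12C(=O)OC[C@H]1CCC(=O)[C@@H]2CC/C(C)=C\CC/C(C)=C\I | intermediate
34 | trimethylsilyl ester of the ring-opened C2 iodide | CC(C)=CCC[C@]1(C(=O)O[Si](C)(C)C)[C@@H](CI)CCC(=O)[C@@H]1CC/C(C)=C\CC/C(C)=C\I | intermediate (not isolated)
35 | C2 alkylzinc iodide of 34 | CC(C)=CCC[C@]1(C(=O)O[Si](C)(C)C)[C@@H](C[Zn]I)CCC(=O)[C@@H]1CC/C(C)=C\CC/C(C)=C\I | intermediate (not isolated)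
36 | trimethylsilyl ester of 37 | CC(C)=CCC[C@]1(C(=O)O[Si](C)(C)C)[C@H]2C/C=C(/C)CC/C=C(/C)CC[C@H]1C(=O)CC2 | intermediate (not isolated)
37 | (1R,11R,15S,3Z,7Z)-4,8-dimethyl-15-(4-methylpent-3-en-1-yl)-12-oxobicyclo[9.3.1]pentadeca-3,7-diene-15-carboxylic acid | CC(C)=CCC[C@]1(C(=O)O)[C@H]2C/C=C(/C)CC/C=C(/C)CC[C@H]1C(=O)CC2 | intermediate
38 | (1R,11R,12S,15S,3Z,7Z)-4,8-dimethyl-15-(4-methylpent-3-en-1-yl)spiro[bicyclo[9.3.1]pentadeca-3,7-diene-12,2'-oxirane]-15-carboxylic acid (CNP0116395.1) | CC(C)=CCC[C@]1(C(=O)O)[C@H]2C/C=C(/C)CC/C=C(/C)CC[C@H]1[C@@]1(CC2)CO1 | target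

Total steps: 18. Longest linear sequence: 15 (steps 1–5 and 9–18).

Steps most likely to fail

1. Step 15 (proposed new method). The anhydride enolate may fragment to a ketene carboxylate, or proton transfer may remove the α′-hydrogen at C11 and erode that centre, faster than the ring closes. The fallback uses known reactions, sets out from 28 and comes back at 33. Anhydride 29 (made with Ac2O as in step 15) is opened with methanol at the less hindered carbonyl to the monomethyl ester F1. LiN(SiMe3)2 (2.1 equiv, −78 °C) forms the carboxylate ester enolate, whose intramolecular Michael addition to the vinyl ketone should give the keto ester acid F2 as a mixture at C1. LiOH hydrolyses the unhindered ester to the keto diacid F3. Ac2O with catalytic Et3N at 60 °C closes the anhydride and equilibrates C1 through the anhydride enol to the cis-fused keto anhydride F4. LiBH(s-Bu)3 then reduces the C2 carbonyl and the ketone to the hydroxy lactone F5, and Dess–Martin periodinane oxidises the secondary alcohol to 33.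

2. Step 17. Acid-promoted Z/E isomerisation or C11 epimerisation may occur during the iodide opening, and oligomerisation or β-hydride elimination may compete with closure of the trans-bridged 12-membered ring. The fallback sets out from 33 and comes back at 37. After the same Me3SiI opening to the iodo silyl ester 34, the ring is closed without a preformed organometallic by nickel-catalysed reductive cross-electrophile coupling of the alkyl iodide with the alkenyl iodide (NiBr2(dme), 4,4′-di-tert-butyl-2,2′-bipyridine, Mn, DMA, high dilution). This radical-chain coupling tolerates the ketone and the silyl ester, and aqueous work-up gives 37. No new isolated compound arises.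

3. Step 18. The ylide may attack the wrong carbonyl face, or its basicity may enolise the ketone and epimerise C11. The fallback sets out from 37 and comes back at 38. Dimethylsulfoxonium methylide (Me3S(O)+ I−, NaH, DMSO, rt) is used instead. Its addition is reversible, so the more stable betaine rather than the faster-formed one decides the configuration at C12. It is also less basic, which lowers the risk at C11. No new compound arises.

Further compounds
F1 | step 15 | monomethyl ester of 28 at the C2 carboxyl (C15–CO2H free) | CC(C)=CCC[C@]([C@@H](CC/C(C)=C\CC/C(C)=C\I)C(=O)C=C)(C(=O)O)CC(=O)OC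
F2 | step 15 | ring-A-closed keto ester acid, mixture at C1 | CC(C)=CCC[C@]1(C(=O)O)C(C(=O)OC)CCC(=O)[C@@H]1CC/C(C)=C\CC/C(C)=C\I
F3 | step 15 | ring-A-closed keto diacid, mixture at C1 | CC(C)=CCC[C@]1(C(=O)O)C(C(=O)O)CCC(=O)[C@@H]1CC/C(C)=C\CC/C(C)=C\I
F4 | step 15 | cis-fused keto anhydride | CC(C)=CCC[C@]12C(=O)OC(=O)[C@H]1CCC(=O)[C@@H]2CC/C(C)=C\CC/C(C)=C\I
F5 | step 15 | cis-fused hydroxy γ-lactone (C12 alcohol, epimers) | CC(C)=CCC[C@]12C(=O)OC[C@H]1CCC(O)[C@@H]2CC/C(C)=C\CC/C(C)=C\I
F0 | step 17 | none | none
F0 | step 18 | none | none
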